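**Retrosynthetic overview**

1. The target is (2S)-naringenin joined C3'–C3''' to (2R,3R)-aromadendrin. Both C2 centres have the same spatial sense (the descriptors differ only because of the C3 hydroxyl), so the target is a C2-symmetric 3',3'''-binaringenin in which one of two homotopic C3 methylenes carries a trans OH.
2. Endgame: global hydrogenolysis ⇐ mono Rubottom hydroxylation (C3 relayed from C2) ⇐ hexa-O-benzyl (2S,2''S)-binaringenin.
3. Key disconnection: the C2–C3 bonds of both rings C, formed together by a twofold chiral-acid-catalysed Petasis–Ferrier rearrangement of a bis(2-aryl-4-methylidene-4H-1,3-benzodioxine). The enabling feature: in each half C2 carries O1 and ring B with its 4'-oxygen para (an aryloxocarbenium, para-quinone-methide-like carbon once ionized), and C3 is the α-carbon of the C4 aryl ketone on ring A (an enol carbon). A temporary O1–C2–O3–C4(=C3H2) dioxine ring stores both partners in one acetal.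
4. The bis(enol acetal) ⇐ Petasis methylenation ⇐ bis(1,3-benzodioxin-4-one) ⇐ benzylation ⇐ acetalization of a biaryl dialdehyde with two molecules of 2,4,6-trihydroxybenzoic acid; the dialdehyde ⇐ Suzuki coupling of 4-(benzyloxy)-3-bromobenzaldehyde with the pinacol boronate made from the same bromide.
5. Ring order: rings A and B are bought; the biaryl bond comes first, the two temporary dioxinone rings second, and both rings C last, in one operation.

Key step: step 6

Assumption: both starting materials (1 and 4) are taken as commercial. The sense of induction of the chiral acid in the key step cannot be derived from precedent, so the catalyst enantiomer that gives 10 in a test reaction is to be used.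

**Route**

Step 1
Reactants: 1 4-(benzyloxy)-3-bromobenzaldehyde
Product: 2 4-(benzyloxy)-3-(4,4,5,5-tetramethyl-1,3,2-dioxaborolan-2-yl)benzaldehyde
Conditions: B2pin2 (1.1 equiv), Pd(dppf)Cl2 (3 mol %), KOAc, dioxane, 85 °C (run on about half of the bromide)
Reagents that add atoms: bis(pinacolato)diboron, CC1(C)OB(OC1(C)C)B1OC(C)(C)C(C)(C)O1
Why: Miyaura borylation, in which zerovalent palladium formed from Pd(dppf)Cl2 inserts into the C–Br bond and acetate-assisted transmetalation with the diboron delivers the aryl boronate, the weak base leaving the aldehyde and the benzyl ether alone and keeping the boronate from coupling with unchanged bromide; no stereocenter is formed.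

Step 2
Reactants: 1 4-(benzyloxy)-3-bromobenzaldehyde; 2 4-(benzyloxy)-3-(4,4,5,5-tetramethyl-1,3,2-dioxaborolan-2-yl)benzaldehyde
Product: 3 6,6'-bis(benzyloxy)biphenyl-3,3'-dicarbaldehyde
Conditions: Pd(OAc)2 (2 mol %), SPhos (4 mol %), K3PO4, toluene/H2O, 80 °C
Reagents that add atoms: none
Why: Suzuki–Miyaura cross-coupling of the aryl bromide with the aryl boronate, each partner supplying one half of the biaryl, in which the electron-rich biarylphosphine speeds coupling of the two ortho-alkoxy partners ahead of protodeboronation and the aldehydes tolerate aqueous phosphate; the biaryl has only two ortho substituents, so no stable stereogenic axis arises.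

Step 3
Reactants: 3 6,6'-bis(benzyloxy)biphenyl-3,3'-dicarbaldehyde; 4 2,4,6-trihydroxybenzoic acid
Product: 7 2,2'-[6,6'-bis(benzyloxy)biphenyl-3,3'-diyl]bis(5,7-dihydroxy-4H-1,3-benzodioxin-4-one) (mixture of acetal stereoisomers), via trimethylsilyl 2,4,6-tris(trimethylsilyloxy)benzoate 5 (not isolated), via tetrakis(trimethylsilyl) ether 6 (not isolated)
Conditions: 4 (2.2 equiv), HMDS, TMSOTf (cat.), CH2Cl2, 40 °C, then evaporation; 3, TMSOTf (0.2 equiv), CH2Cl2, –78 to –20 °C; then MeOH, 0 °C
Reagents that add atoms: none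
Why: Silyl-triflate-catalysed acetalization of an aldehyde with a silyl ester/silyl ether pair (the usual first operation of a Petasis–Ferrier sequence), in which the carboxyl group and one ortho oxygen of each of two molecules of the persilylated acid cap one electron-rich aldehyde as a six-membered acyl aryl acetal with loss of hexamethyldisiloxane, silylation also protecting the acid against decarboxylation; the acetal carbons need no control because they are flattened again in step 6.

Step 4
Reactants: 7 2,2'-[6,6'-bis(benzyloxy)biphenyl-3,3'-diyl]bis(5,7-dihydroxy-4H-1,3-benzodioxin-4-one)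
Product: 8 2,2'-[6,6'-bis(benzyloxy)biphenyl-3,3'-diyl]bis[5,7-bis(benzyloxy)-4H-1,3-benzodioxin-4-one]
Conditions: BnBr, K2CO3, n-Bu4NI (cat.), DMF, 50 °C
Reagents that add atoms: benzyl bromide, BrCc1ccccc1
Why: Williamson etherification with excess benzyl bromide alkylates all four phenols, including the two hydrogen-bonded to the lactone carbonyls, and the acyl aryl acetal is stable to carbonate.

Step 5
Reactants: 8 2,2'-[6,6'-bis(benzyloxy)biphenyl-3,3'-diyl]bis[5,7-bis(benzyloxy)-4H-1,3-benzodioxin-4-one]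
Product: 9 2,2'-[6,6'-bis(benzyloxy)biphenyl-3,3'-diyl]bis[5,7-bis(benzyloxy)-4-methylidene-4H-1,3-benzodioxine]
Conditions: Cp2TiMe2, toluene/THF, 65 °C, dark; filtration through basic Al2O3
Reagents that add atoms: dimethyltitanocene, C[Ti](C)(C1C=CC=C1)C1C=CC=C1
Why: Petasis methylenation, in which Cp2Ti=CH2 formed thermally from Cp2TiMe2 olefinates both lactone carbonyls through oxatitanacyclobutanes under non-acidic conditions that leave the acetals and benzyl ethers alone, as in the second operation of Petasis–Ferrier sequences.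

Step 6
Reactants: 9 2,2'-[6,6'-bis(benzyloxy)biphenyl-3,3'-diyl]bis[5,7-bis(benzyloxy)-4-methylidene-4H-1,3-benzodioxine]
Product: 10 (2S,2'S)-2,2'-[6,6'-bis(benzyloxy)biphenyl-3,3'-diyl]bis[5,7-bis(benzyloxy)-2,3-dihydro-4H-chromen-4-one]
Conditions: 3,3'-bis(2,4,6-triisopropylphenyl)-1,1'-binaphthyl-2,2'-diyl N-triflylphosphoramide (10 mol %, the antipode that furnishes the 2S,2'S configuration), 5 Å MS, toluene (0.02 M), –40 to 0 °C
Reagents that add atoms: none
Why: Proposed new method: a catalytic enantioselective, twofold Petasis–Ferrier rearrangement of a benzo-fused enol acetal; the closest known reactions are the Lewis-acid-promoted Petasis–Ferrier rearrangement of 4-methylidene-1,3-dioxanes to tetrahydropyran-4-ones and the chiral-phosphoric-acid-catalysed aza-Petasis–Ferrier rearrangement of hemiaminal vinyl ethers. In each arm the chiral acid protonates the enol-ether oxygen O3 and the C2–O3 bond ionizes, helped by the O1 lone pair and the para benzyloxy group of ring B, to a contact ion pair in which the aryloxocarbenium ion (O1=C2, para-quinone-methide-like) and the enol of the ring A ketone remain tethered through ring A and are both held by the chiral phosphoramidate (ion pairing to the cation, hydrogen bond to the enol OH). The enol carbon C3 then adds to C2 and closes ring C in a 6-(enolendo)-endo-trig mode, the mode of Prins and oxa-Pictet–Spengler closures, and proton loss gives the ketone and returns the catalyst. The acetal stereocenters of 9 are erased on ionization, so all its stereoisomers converge, and each new C2 is set by the chiral anion alone (catalyst control, both arms independently, so the twofold reaction should raise the enantiomeric purity of the C2-symmetric product at the cost of some meso isomer, to be removed by crystallization). The step needs C–C closure to outrun hydrolysis and Friedel–Crafts attack of the cation on ring A of another molecule, which the tether (six-membered closure), high dilution and molecular sieves should secure, while O-recombination or C-protonation of the enol ether only returns 9.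

Step 7
Reactants: 10 (2S,2'S)-2,2'-[6,6'-bis(benzyloxy)biphenyl-3,3'-diyl]bis[5,7-bis(benzyloxy)-2,3-dihydro-4H-chromen-4-one]
Product: 11 (2S)-5,7-bis(benzyloxy)-2-{6,6'-bis(benzyloxy)-3'-[(2S)-5,7-bis(benzyloxy)-4-(trimethylsilyloxy)-2H-chromen-2-yl]biphenyl-3-yl}-2,3-dihydro-4H-chromen-4-one
Conditions: TMSOTf (1.0 equiv), Et3N, CH2Cl2, –20 °C; used crude
Reagents that add atoms: trimethylsilyl trifluoromethanesulfonate, C[Si](C)(C)OS(=O)(=O)C(F)(F)F
Why: Silyl enol ether formation by soft enolization avoids a free enolate and with it the retro-oxa-Michael ring opening that would racemize C2, and because the two ketones are homotopic through the C2 axis one equivalent of TMSOTf can give only one mono enol ether, in a statistical mixture with unchanged 10 (recycled after step 8) and the bis enol ether.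

Step 8
Reactants: 11 (2S)-5,7-bis(benzyloxy)-2-{6,6'-bis(benzyloxy)-3'-[(2S)-5,7-bis(benzyloxy)-4-(trimethylsilyloxy)-2H-chromen-2-yl]biphenyl-3-yl}-2,3-dihydro-4H-chromen-4-one
Product: 13 (2S)-5,7-bis(benzyloxy)-2-{6,6'-bis(benzyloxy)-3'-[(2R,3R)-5,7-bis(benzyloxy)-3-hydroxy-4-oxo-3,4-dihydro-2H-chromen-2-yl]biphenyl-3-yl}-2,3-dihydro-4H-chromen-4-one, via 4-(trimethylsilyloxy)-3,4-epoxide 12 (not isolated)
Conditions: DMDO, acetone/CH2Cl2, –40 °C; then MeOH, citric acid (cat.), 0 °C
Reagents that add atoms: dimethyldioxirane, CC1(C)OO1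
Why: Rubottom oxidation, in which dimethyldioxirane epoxidizes the enol ether from the face anti to the C2 aryl group (substrate control by the stereocenter set in step 6) and methanolysis of the silyloxy epoxide gives the 2,3-trans α-hydroxy ketone with the (2R,3R) configuration, the alcohol being separable by chromatography from recovered 10 and from doubly hydroxylated material.

Step 9
Reactants: 13 (2S)-5,7-bis(benzyloxy)-2-{6,6'-bis(benzyloxy)-3'-[(2R,3R)-5,7-bis(benzyloxy)-3-hydroxy-4-oxo-3,4-dihydro-2H-chromen-2-yl]biphenyl-3-yl}-2,3-dihydro-4H-chromen-4-one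
Product: 14 (2S)-2-{6,6'-dihydroxy-3'-[(2R,3R)-3,5,7-trihydroxy-4-oxo-3,4-dihydro-2H-chromen-2-yl]biphenyl-3-yl}-5,7-dihydroxy-2,3-dihydro-4H-chromen-4-one (CNP0201582.1)
Conditions: H2 (1 atm), 10% Pd/C, EtOAc/MeOH, rt
Reagents that add atoms: none
Why: Hydrogenolysis of the six benzyl ethers over palladium on carbon is neutral, so neither the flavanone nor the dihydroflavonol unit enolizes or ring-opens and the three stereocenters stay untouched, the reaction being stopped after uptake of six equivalents of hydrogen to spare the benzylic C2–O1 bonds.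

**Compound list**

1 | 4-(benzyloxy)-3-bromobenzaldehyde | O=Cc1ccc(OCc2ccccc2)c(Br)c1 | starting material
2 | 4-(benzyloxy)-3-(4,4,5,5-tetramethyl-1,3,2-dioxaborolan-2-yl)benzaldehyde | O=Cc1ccc(OCc2ccccc2)c(B2OC(C)(C)C(C)(C)O2)c1 | intermediate
3 | 6,6'-bis(benzyloxy)biphenyl-3,3'-dicarbaldehyde | O=Cc1ccc(OCc2ccccc2)c(c1)-c1cc(C=O)ccc1OCc1ccccc1 | intermediate
4 | 2,4,6-trihydroxybenzoic acid | OC(=O)c1c(O)cc(O)cc1O | starting material
5 | trimethylsilyl 2,4,6-tris(trimethylsilyloxy)benzoate | C[Si](C)(C)OC(=O)c1c(O[Si](C)(C)C)cc(O[Si](C)(C)C)cc1O[Si](C)(C)C | intermediate (not isolated)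
6 | 2,2'-[6,6'-bis(benzyloxy)biphenyl-3,3'-diyl]bis[5,7-bis(trimethylsilyloxy)-4H-1,3-benzodioxin-4-one] (acetal carbons unassigned) | O=C1OC(c2ccc(OCc3ccccc3)c(-c3cc(C4OC(=O)c5c(O[Si](C)(C)C)cc(O[Si](C)(C)C)cc5O4)ccc3OCc3ccccc3)c2)Oc2cc(O[Si](C)(C)C)cc(O[Si](C)(C)C)c21 | intermediate (not isolated)
7 | 2,2'-[6,6'-bis(benzyloxy)biphenyl-3,3'-diyl]bis(5,7-dihydroxy-4H-1,3-benzodioxin-4-one) (acetal carbons unassigned) | O=C1OC(c2ccc(OCc3ccccc3)c(-c3cc(C4OC(=O)c5c(O)cc(O)cc5O4)ccc3OCc3ccccc3)c2)Oc2cc(O)cc(O)c21 | intermediate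
8 | 2,2'-[6,6'-bis(benzyloxy)biphenyl-3,3'-diyl]bis[5,7-bis(benzyloxy)-4H-1,3-benzodioxin-4-one] (acetal carbons unassigned) | O=C1OC(c2ccc(OCc3ccccc3)c(-c3cc(C4OC(=O)c5c(OCc6ccccc6)cc(OCc6ccccc6)cc5O4)ccc3OCc3ccccc3)c2)Oc2cc(OCc3ccccc3)cc(OCc3ccccc3)c21 | intermediate
9 | 2,2'-[6,6'-bis(benzyloxy)biphenyl-3,3'-diyl]bis[5,7-bis(benzyloxy)-4-methylidene-4H-1,3-benzodioxine] (acetal carbons unassigned) | C=C1OC(c2ccc(OCc3ccccc3)c(-c3cc(C4OC(=C)c5c(OCc6ccccc6)cc(OCc6ccccc6)cc5O4)ccc3OCc3ccccc3)c2)Oc2cc(OCc3ccccc3)cc(OCc3ccccc3)c21 | intermediate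
10 | (2S,2'S)-2,2'-[6,6'-bis(benzyloxy)biphenyl-3,3'-diyl]bis[5,7-bis(benzyloxy)-2,3-dihydro-4H-chromen-4-one] (hexa-O-benzyl (2S,2''S)-3',3'''-binaringenin) | O=C1C[C@@H](c2ccc(OCc3ccccc3)c(-c3cc([C@H]4Oc5cc(OCc6ccccc6)cc(OCc6ccccc6)c5C(=O)C4)ccc3OCc3ccccc3)c2)Oc2cc(OCc3ccccc3)cc(OCc3ccccc3)c21 | intermediate
11 | mono(trimethylsilyl enol ether) of 10, both C2 centres S | O=C1C[C@@H](c2ccc(OCc3ccccc3)c(-c3cc([C@H]4Oc5cc(OCc6ccccc6)cc(OCc6ccccc6)c5C(O[Si](C)(C)C)=C4)ccc3OCc3ccccc3)c2)Oc2cc(OCc3ccccc3)cc(OCc3ccccc3)c21 | intermediate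
12 | 4-(trimethylsilyloxy)-3,4-epoxide of 11, epoxide oxygen anti to the 2-aryl group | O=C1C[C@@H](c2ccc(OCc3ccccc3)c(-c3cc([C@H]4Oc5cc(OCc6ccccc6)cc(OCc6ccccc6)c5[C@]5(O[Si](C)(C)C)O[C@H]45)ccc3OCc3ccccc3)c2)Oc2cc(OCc3ccccc3)cc(OCc3ccccc3)c21 | intermediate (not isolated)
13 | hexa-O-benzyl ether of the target: (2S)-flavanone unit and (2R,3R)-3-hydroxyflavanone unit | O=C1C[C@@H](c2ccc(OCc3ccccc3)c(-c3cc([C@H]4Oc5cc(OCc6ccccc6)cc(OCc6ccccc6)c5C(=O)[C@@H]4O)ccc3OCc3ccccc3)c2)Oc2cc(OCc3ccccc3)cc(OCc3ccccc3)c21 | intermediate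
14 | CNP0201582.1, (2S)-naringenin-(3'→3''')-(2R,3R)-aromadendrin | O=C1C[C@@H](c2ccc(O)c(-c3cc([C@H]4Oc5cc(O)cc(O)c5C(=O)[C@@H]4O)ccc3O)c2)Oc2cc(O)cc(O)c21 | target

**Step count and weak points**

Total step count: 9. Longest linear sequence: 9 steps (1 to 14).

Steps most likely to fail:

1. Step 6 (Proposed new method). The chiral anion may not discriminate the two faces of the oxocarbenium ion well enough; in a twofold reaction this shows up as meso isomer. The ion pair may also be lost to hydrolysis or to intermolecular Friedel–Crafts alkylation. Fallback with known chemistry, setting out from 9 and returning at 10: the classical Lewis-acid Petasis–Ferrier conditions (Me2AlCl, CH2Cl2, –78 °C) should give the stereoisomer mixture of the bis-flavanone F1. Dehydrogenation with DDQ (dioxane, 100 °C) removes both stereocenters and gives the bis-flavone F2. Asymmetric hydrogenation (H2, Ru(cod)(2-methylallyl)2 with a chiral N-heterocyclic carbene ligand, KOt-Bu) then sets both C2 centres under catalyst control; it is expected to run on to the bis(cis-flavan-4-ol) F3, which Dess–Martin periodinane oxidizes back to the ketone 10.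

2. Step 7. Nothing differentiates the two homotopic ketones, so mono-silylation stops at a statistical mixture and much of the material has to be recycled or is lost as doubly functionalized product. Fallback by cross-coupling of two differentiated halves, setting out from 1 and 4 and returning at 13: acid 4 is persilylated to 5 as in step 3 and condensed with aldehyde 1 under the same silyl triflate catalysis to the bis(trimethylsilyl ether) F4, and methanolysis gives the monomeric dihydroxy benzodioxinone F5. Benzylation as in step 4 gives the tribenzyl benzodioxinone F6, methylenation as in step 5 gives the enol acetal F7, and the rearrangement of step 6 gives the (S)-3'-bromoflavanone F8, which can be recrystallized to raise its enantiomeric purity. One portion of F8 is converted completely (excess TMSOTf, Et3N) to the silyl enol ether F9, oxidized with DMDO via the silyloxy epoxide F10, and methanolysed to the (2R,3R)-3-hydroxy bromide F11. The other portion is borylated as in step 1 (B2pin2, Pd(dppf)Cl2, KOAc, dioxane, 80 °C) to the pinacol boronate F12. Suzuki coupling of F11 and F12 under mild conditions (Pd(OAc)2, SPhos, K3PO4, THF/H2O, 40 °C) gives 13.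

3. Step 9. Hydrogenolysis may go too far: cleavage of the benzylic C2–O1 bonds (ring opening to dihydrochalcones) or reduction of the ketones before the hindered benzyl ethers next to the biaryl bond are gone. Fallback, setting out from 13 and returning at 14: Lewis-acid debenzylation with a cation scavenger (BCl3, pentamethylbenzene, CH2Cl2, –78 °C), which uses no hydrogen and makes no new compound on the way.

**Further compounds**

F1 | step 6 | 2,2'-[6,6'-bis(benzyloxy)biphenyl-3,3'-diyl]bis[5,7-bis(benzyloxy)-2,3-dihydro-4H-chromen-4-one], mixture of stereoisomers | O=C1CC(c2ccc(OCc3ccccc3)c(-c3cc(C4Oc5cc(OCc6ccccc6)cc(OCc6ccccc6)c5C(=O)C4)ccc3OCc3ccccc3)c2)Oc2cc(OCc3ccccc3)cc(OCc3ccccc3)c21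
F2 | step 6 | 2,2'-[6,6'-bis(benzyloxy)biphenyl-3,3'-diyl]bis[5,7-bis(benzyloxy)-4H-chromen-4-one] | O=c1cc(-c2ccc(OCc3ccccc3)c(-c3cc(-c4cc(=O)c5c(OCc6ccccc6)cc(OCc6ccccc6)cc5o4)ccc3OCc3ccccc3)c2)oc2cc(OCc3ccccc3)cc(OCc3ccccc3)c12
F3 | step 6 | (2S,4S,2'S,4'S)-2,2'-[6,6'-bis(benzyloxy)biphenyl-3,3'-diyl]bis[5,7-bis(benzyloxy)-3,4-dihydro-2H-chromen-4-ol] (2,4-cis in each unit) | O[C@H]1C[C@@H](c2ccc(OCc3ccccc3)c(-c3cc([C@H]4Oc5cc(OCc6ccccc6)cc(OCc6ccccc6)c5[C@@H](O)C4)ccc3OCc3ccccc3)c2)Oc2cc(OCc3ccccc3)cc(OCc3ccccc3)c21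
F4 | step 7 | 2-[4-(benzyloxy)-3-bromophenyl]-5,7-bis(trimethylsilyloxy)-4H-1,3-benzodioxin-4-one (acetal carbon unassigned) | O=C1OC(c2ccc(OCc3ccccc3)c(Br)c2)Oc2cc(O[Si](C)(C)C)cc(O[Si](C)(C)C)c21
F5 | step 7 | 2-[4-(benzyloxy)-3-bromophenyl]-5,7-dihydroxy-4H-1,3-benzodioxin-4-one (acetal carbon unassigned) | O=C1OC(c2ccc(OCc3ccccc3)c(Br)c2)Oc2cc(O)cc(O)c21
F6 | step 7 | 5,7-bis(benzyloxy)-2-[4-(benzyloxy)-3-bromophenyl]-4H-1,3-benzodioxin-4-one (acetal carbon unassigned) | O=C1OC(c2ccc(OCc3ccccc3)c(Br)c2)Oc2cc(OCc3ccccc3)cc(OCc3ccccc3)c21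
F7 | step 7 | 5,7-bis(benzyloxy)-2-[4-(benzyloxy)-3-bromophenyl]-4-methylidene-4H-1,3-benzodioxine (acetal carbon unassigned) | C=C1OC(c2ccc(OCc3ccccc3)c(Br)c2)Oc2cc(OCc3ccccc3)cc(OCc3ccccc3)c21
F8 | step 7 | (2S)-5,7-bis(benzyloxy)-2-[4-(benzyloxy)-3-bromophenyl]-2,3-dihydro-4H-chromen-4-one | O=C1C[C@@H](c2ccc(OCc3ccccc3)c(Br)c2)Oc2cc(OCc3ccccc3)cc(OCc3ccccc3)c21
F9 | step 7 | (2S)-5,7-bis(benzyloxy)-2-[4-(benzyloxy)-3-bromophenyl]-4-(trimethylsilyloxy)-2H-chromene | C[Si](C)(C)OC1=C[C@@H](c2ccc(OCc3ccccc3)c(Br)c2)Oc2cc(OCc3ccccc3)cc(OCc3ccccc3)c21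
F10 | step 7 | 4-(trimethylsilyloxy)-3,4-epoxide of F9, epoxide oxygen anti to the 2-aryl group | Brc1cc(ccc1OCc1ccccc1)[C@H]1Oc2cc(OCc3ccccc3)cc(OCc3ccccc3)c2[C@]2(O[Si](C)(C)C)O[C@H]12
F11 | step 7 | (2R,3R)-5,7-bis(benzyloxy)-2-[4-(benzyloxy)-3-bromophenyl]-3-hydroxy-2,3-dihydro-4H-chromen-4-one | Brc1cc(ccc1OCc1ccccc1)[C@H]1Oc2cc(OCc3ccccc3)cc(OCc3ccccc3)c2C(=O)[C@@H]1O
F12 | step 7 | (2S)-5,7-bis(benzyloxy)-2-[4-(benzyloxy)-3-(4,4,5,5-tetramethyl-1,3,2-dioxaborolan-2-yl)phenyl]-2,3-dihydro-4H-chromen-4-one | O=C1C[C@@H](c2ccc(OCc3ccccc3)c(B3OC(C)(C)C(C)(C)O3)c2)Oc2cc(OCc3ccccc3)cc(OCc3ccccc3)c21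
F0 | step 9 | none | none
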